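Readings and results stem from a simulated flask with made-up constants; noise was put on by code.

Watch the free base when you repeat this flask.

- green: electrophile 13 mM; free base 14.3 mM; protonated nucleophile 52 mM; run made earlier
- flask: electrophile 13 mM; free base 14.3 mM; protonated nucleophile 26.0 mM; time 5.0 d

- green (time / h: electrophile / %, target / %): 3.00: 65.4, 26.1; 6.00: 51.9, 36.8; 10.0: 42.4, 43.7; 12.0: 40.4, 45.0

(scatter of a reading: 0.5 percentage points)

- what has gone from electrophile into another species counts as reacted, even if it can come back
- the earlier runs do not show how much of nucleophile is bound; that part of a forecast is a guess

- part of the electrophile that has reacted at 5.0 d
- share of the unused nucleophile that is free and not bound as protonated nucleophile, at 5.0 d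

I read the run in slow motion. In the first instants I take the free base to pull nucleophile out of protonated nucleophile, and the green run makes 26.1% of target by 3.00 h. In the middle the green run tires: target gains 1.3 percentage points over its last 2.00 h, far less than at the start, with 40.4% of electrophile still there.

So I freeze what pays. I assume each target costs two free base, one to free its nucleophile and one to take up the acid its coupling releases. The charge then pays for 55.0% of target; I call this the base allowance, the share of the electrophile charged that the free base pays for at two per target. Free base is then the limiting reagent, since 1.10 per electrophile is less than two. Protonated nucleophile does not enter the allowance, so lowering it leaves that figure unchanged.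

For the end I freeze a second ratio. The electrophile that neither reading shows stands to the electrophile left at 0.361 in the last green reading. With target at the allowance and the rest split that way, I expect 66.9% reacted.

The forecast says 60% reacted (50% to 70%) and 12% free (2% to 35%), noting: “Halving the protonated nucleophile changes the base supply little”. My figure stands 6.9 points above its own.

The flask gives 69.3% reacted and 0.614% free.

    electrophile + nucleophile → acid set free + target (k = 13.4 M⁻¹ h⁻¹)
    nucleophile + acid set free ⇌ protonated nucleophile, settled at all times (K = 85300 M⁻¹)
    acid set free + free base ⇌ salt of the base, settled at all times (K = 75000 M⁻¹)
    electrophile ⇌ dormant form (K = 0.370, k = 0.0402 h⁻¹)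
    2 free base → self-condensation product (k = 4.62 M⁻¹ h⁻¹)

At 5.0 d this flask holds 57.9% target, a little past the allowance, with free base down to 0.651%. It has not come to rest: by 50.0 d the reacted part reaches 81.5% and target 74.6%, while acid set free climbs from 1.90 mM to 6.13 mM.

In a neighbour flask with 52 mM of electrophile the allowance is 13.7%, and the same split gives 36.6% reacted. The computed neighbour gives 41.2%, with 19.3% target.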